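A bend smaller than its own scatter cannot show an enzyme dying, so the thing to watch here is target at half time against target at the end.

| flask | starting material | second substrate | free enzyme | temperature | remark | time |
|---|---|---|---|---|---|---|
| winter | 0.013 M | 0.036 M | 2 µM | 14 °C | run made earlier |  |
| autumn | 0.030 M | 0.036 M | 2 µM | 31 °C | run made earlier |  |
| grey | 0.020 M | 0.0360 M | 2.0 µM | 7 °C |  | 6.0 min |
| violet | 0.020 M | 0.0360 M | 2.0 µM | 37 °C |  | 6.0 min |
| ochre | 0.020 M | 0.0360 M | 2.0 µM | 22 °C |  | 6.0 min |

winter run (percent of the starting material charged): time / min: target / % = 0.250: 0; 0.667: 2.0; 1.33: 3.2; 2.00: 4.3; 3.00: 8.6; 4.00: 11.9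

autumn run (percent of the starting material charged): time / s: target / % = 12.0: 0.9; 25.0: 1.7; 40.0: 2.4; 50.0: 5.3; 60.0: 3.0; 80.0: 3.7

(each reading ± 1 percentage point)



- the flask that comes out highest in amount of target, in percent of the starting material charged, or "all alike" when all lie within 1.5 percentage points (grey / violet / ochre / all alike)
- target at the end, in percent of the starting material charged, grey
- target at the end, in percent of the starting material charged, violet
- target at the end, in percent of the starting material charged, ochre

Two people read these runs. In the autumn run target gained 2.4% by 40.0 s, then 1.3 percentage points by 80.0 s. The first person says heat is killing the free enzyme. A catalyst decaying at a steady pace loses the same factor over each equal stretch, so the two half-run gains count its lifetimes. Call n the lifetimes in the run: 2 ln(first-half gain / second-half gain). The autumn readings give n = 1.23, which is a lifetime of 1.09 min. Violet's 6.0 min would then hold 5.50 lifetimes, even before its extra warmth.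

The second person says the line is straight. The end reading falls short of the doubled middle reading by 1.1 points, but that shortfall carries a scatter of 2.2 points. The winter run's gains do not fall at all: 4.3%, then 7.6 points.

I side with the second person. I take the rate as independent of the charge, and read 0.387 mM min⁻¹ for winter and 0.833 mM min⁻¹ for autumn. Violet is warmer than autumn, so it should pass 25.0%. Ochre lies between the two runs, so between 11.6% and that figure. Grey, colder than winter, stays below the lower one. Violet therefore comes out highest.

The forecast takes the first person's side, “the enzyme is probably dying by heat”, and gives 6.5% for grey, 3.5% for violet, 16% for ochre, with ochre highest.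

The flasks gave 6.64% for grey, 29.7% for violet and 19.7% for ochre, so violet is highest.

    free enzyme → unfolded enzyme (k = 0.00220 min⁻¹, Ea = 221 kJ mol⁻¹)
    starting material + free enzyme ⇌ first complex (K = 140 M⁻¹, k = 3.13 × 10⁵ M⁻¹ s⁻¹, Ea = 31.0 kJ mol⁻¹, ΔH = −33.0 kJ mol⁻¹)
    first complex ⇌ loaded enzyme + first product (K = 0.177 M, k = 4170 min⁻¹, Ea = 54.0 kJ mol⁻¹, ΔH = −60.0 kJ mol⁻¹)
    second substrate + loaded enzyme ⇌ second complex (K = 6.64 M⁻¹, k = 75200 M⁻¹ s⁻¹, Ea = 21.0 kJ mol⁻¹, ΔH = −87.0 kJ mol⁻¹)
    second complex → free enzyme + target (k = 3390 min⁻¹, Ea = 72.0 kJ mol⁻¹)
    first product → by-product carried off (k = 0.254 min⁻¹, Ea = 79.0 kJ mol⁻¹)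
    (constants at 37 °C)

Violet's resting state at 6.00 min was loaded enzyme, at 68.0%, and unfolded enzyme stood at 0.0729%. Violet's target went 15.5% at 3.00 min, then 29.7% at 6.00 min, so the same count gives n = 0.159, against the 5.50 lifetimes reckoned from the autumn readings. Ochre's 9.96% and 19.7% give n = 0.0501. The first person's unfolding does show in a longer violet run, which held 7.66% of its catalyst as unfolded enzyme at 60.0 min.

Readings and results are simulated with made-up constants; scatter was added.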